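**Plan**

1. Locants follow chroman-2-one numbering: unprimed for the half on ring A (5,7-dioxygenated arene), primed for the half on ring B (5',6',7',8'-tetraoxygenated arene). The enabling feature is that the lactone carbonyls C2 and C2' sit on the directly bonded carbons C3 and C3'. Each is esterified by the phenol oxygen (O1 of ring A, O1' of ring B) of the arene held at C4 or C4'. One oxidation level up, C2–C3–C3'–C2' is therefore the cis adduct of two CO molecules to an alkyne C3≡C3'.
2. Cuts, in order: the eight O–CH3 bonds; the C3–H and C3'–H bonds (back to the C3=C3' alkene); in one operation O1–C2, C2–C3, C3'–C2' and C2'–O1' (back to bis-phenol alkyne 24); C3'–C4' (acetylide plus ketone 18); C3–C4 (silylacetylide plus ketone 4); the two aryl–C(=O) bonds.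
3. Forward: each diaryl ketone is made by acylation. The chain is joined as C4–C3≡C3' and then C3'–C4'. Both lactone rings arise together in step 11.
4. Stereochemistry: C4 and C4' come from phosphoric-acid-catalysed transfer hydrogenation of ortho-quinone methides, using the two enantiomers of one catalyst. C3 and C3' come from syn hydrogenation of the Z alkene on the face opposite both C4 aryl groups.

Key step: step 11

Assumption: the phosphoric acid is taken to deliver hydride selectively to one face of 9. The sense of induction is not assigned in advance, so the catalyst enantiomers of steps 3 and 9 are chosen by trial.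

Remark: the carbon that becomes C4 keeps one spatial arrangement throughout. Its descriptor reads S in 10–12, R in 21–24 and S in 25–27 only because the ranking of its substituents changes. The same holds for C4', which reads S in 23 and 24 and R in 25–27.

**Step 1**
Reactants: 1 1,3,5-trimethoxybenzene; 2 4-methoxybenzoyl chloride
Product: 4 (2-hydroxy-4,6-dimethoxyphenyl)(4-methoxyphenyl)methanone, via (4-methoxyphenyl)(2,4,6-trimethoxyphenyl)methanone 3 (not isolated)
Conditions: AlCl3 (2.5 equiv), CH2Cl2, 0 °C → reflux; then H2O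
Reagents that add atoms: none
Why: Friedel–Crafts acylation of the threefold-symmetric arene can give only ketone 3, and the aluminium chelate between its carbonyl and one of the two equivalent ortho methoxy groups then directs the familiar selective ortho O-demethylation, which should stop after one methyl group because the aluminium phenoxide ties up the carbonyl oxygen.

**Step 2**
Reactants: 4 (2-hydroxy-4,6-dimethoxyphenyl)(4-methoxyphenyl)methanone; 5 trimethylsilylacetylene
Product: 8 racemic 2-[1-hydroxy-1-(4-methoxyphenyl)-3-(trimethylsilyl)prop-2-yn-1-yl]-3,5-dimethoxyphenol, via lithium trimethylsilylacetylide 6 (not isolated), via lithium 2-(4-methoxybenzoyl)-3,5-dimethoxyphenolate 7 (not isolated)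
Conditions: 5 (3.5 equiv), n-BuLi (3.3 equiv), THF, −78 °C; then 4, −78 °C → rt; then H2O; used crude
Reagents that add atoms: none
Why: 1,2-addition of a slim lithium acetylide to a non-enolisable diaryl ketone tolerates the two ortho substituents once the phenol has consumed one equivalent of base, and the racemic carbinol centre does not matter because step 3 makes it planar.

**Step 3**
Reactants: 8 racemic 2-[1-hydroxy-1-(4-methoxyphenyl)-3-(trimethylsilyl)prop-2-yn-1-yl]-3,5-dimethoxyphenol
Product: 10 2-[(1S)-1-(4-methoxyphenyl)-3-(trimethylsilyl)prop-2-yn-1-yl]-3,5-dimethoxyphenol, via ring A ortho-quinone methide 9 (not isolated)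
Conditions: 3,3'-bis(2,4,6-triisopropylphenyl)-1,1'-binaphthyl-2,2'-diyl hydrogen phosphate (10 mol %, enantiomer giving the S configuration of 10), diethyl 2,6-dimethyl-1,4-dihydropyridine-3,5-dicarboxylate (1.5 equiv), 4 Å MS, CH2Cl2, 0 °C → rt
Reagents that add atoms: none
Why: Chiral-phosphoric-acid-catalysed dehydration to an ortho-quinone methide followed by asymmetric transfer hydrogenation with a Hantzsch ester is an established route from 2-(1-aryl-1-hydroxyprop-2-ynyl)phenols to diarylmethyl alkynes; the acid binds the quinone methide oxygen and the dihydropyridine N–H together so that hydride reaches one face of C4, and the silyl group blocks hydride addition at the alkyne terminus.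

**Step 4**
Reactants: 10 2-[(1S)-1-(4-methoxyphenyl)-3-(trimethylsilyl)prop-2-yn-1-yl]-3,5-dimethoxyphenol
Product: 11 2-[(1S)-1-(4-methoxyphenyl)prop-2-yn-1-yl]-3,5-dimethoxyphenol
Conditions: Bu4NF (1.1 equiv), AcOH (1.2 equiv), THF, 0 °C
Reagents that add atoms: none
Why: Fluoride-induced protodesilylation of an alkynylsilane is fast, and the acetic acid buffer keeps the medium too weakly basic to ionise the doubly benzylic propargylic C4–H, so neither allene formation nor racemisation is expected.

**Step 5**
Reactants: 11 2-[(1S)-1-(4-methoxyphenyl)prop-2-yn-1-yl]-3,5-dimethoxyphenol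
Product: 12 tert-butyl{2-[(1S)-1-(4-methoxyphenyl)prop-2-yn-1-yl]-3,5-dimethoxyphenoxy}dimethylsilane
Conditions: TBSCl (1.3 equiv), imidazole (2.5 equiv), DMF, rt
Reagents that add atoms: tert-butyldimethylsilyl chloride, CC(C)(C)[Si](C)(C)Cl
Why: Standard phenol silylation masks the ring A phenol, so that step 8 needs only one lithiation and this oxygen cannot add to the alkyne terminus of quinone methide 22 in step 9.

**Step 6**
Reactants: 13 1,2,3,4-tetramethoxybenzene
Product: 16 2,3,4,5-tetramethoxyphenol, via (2,3,4,5-tetramethoxyphenyl)lithium 14 (not isolated), via dimethyl (2,3,4,5-tetramethoxyphenyl)boronate 15 (not isolated)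
Conditions: n-BuLi (1.1 equiv), TMEDA, THF, 0 °C; B(OMe)3 (1.5 equiv), −78 °C → rt; then 30% aq. H2O2, 0 °C → rt
Reagents that add atoms: hydrogen peroxide, OO
Why: Methoxy-directed ortho-lithiation (the two free positions are equivalent), borylation and oxidative boron-to-oxygen aryl migration form the standard one-flask conversion of an arene C–H bond into a phenol.

**Step 7**
Reactants: 16 2,3,4,5-tetramethoxyphenol; 2 4-methoxybenzoyl chloride
Product: 18 (2-hydroxy-3,4,5,6-tetramethoxyphenyl)(4-methoxyphenyl)methanone, via 2,3,4,5-tetramethoxyphenyl 4-methoxybenzoate 17 (not isolated)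
Conditions: Hf(OTf)4 (10 mol %), toluene–MeNO2, 100 °C
Reagents that add atoms: none
Why: Metal-triflate-catalysed O-acylation followed by Fries rearrangement is a known direct ortho-acylation of electron-rich phenols, and here the acyl group has only one free ring position, ortho to the oxygen, to migrate to.

**Step 8**
Reactants: 12 tert-butyl{2-[(1S)-1-(4-methoxyphenyl)prop-2-yn-1-yl]-3,5-dimethoxyphenoxy}dimethylsilane; 18 (2-hydroxy-3,4,5,6-tetramethoxyphenyl)(4-methoxyphenyl)methanone
Product: 21 2-[(4R)-4-{2-[(tert-butyldimethylsilyl)oxy]-4,6-dimethoxyphenyl}-1-hydroxy-1,4-bis(4-methoxyphenyl)but-2-yn-1-yl]-3,4,5,6-tetramethoxyphenol as both C1 epimers, via lithium acetylide 19 (not isolated), via lithium 2-(4-methoxybenzoyl)-3,4,5,6-tetramethoxyphenolate 20 (not isolated)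
Conditions: 12, n-BuLi (1.0 equiv), THF, −78 °C; 18 (1.3 equiv), LiN(SiMe3)2 (1.3 equiv), THF, −78 °C; combine, −78 → 0 °C; then H2O; used crude
Reagents that add atoms: none
Why: 1,2-addition of a lithium acetylide to a non-enolisable diaryl ketone forms C3'–C4'; one equivalent of base at −78 °C removes only the kinetically far more acidic C(sp)–H and leaves C4–H alone, and the mixed carbinol configuration is erased in step 9.

**Step 9**
Reactants: 21 2-[(4R)-4-{2-[(tert-butyldimethylsilyl)oxy]-4,6-dimethoxyphenyl}-1-hydroxy-1,4-bis(4-methoxyphenyl)but-2-yn-1-yl]-3,4,5,6-tetramethoxyphenol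
Product: 23 2-[(1S,4R)-4-{2-[(tert-butyldimethylsilyl)oxy]-4,6-dimethoxyphenyl}-1,4-bis(4-methoxyphenyl)but-2-yn-1-yl]-3,4,5,6-tetramethoxyphenol, via ring B ortho-quinone methide 22 (not isolated)
Conditions: 3,3'-bis(2,4,6-triisopropylphenyl)-1,1'-binaphthyl-2,2'-diyl hydrogen phosphate (10 mol %, enantiomer giving 23 as drawn), diethyl 2,6-dimethyl-1,4-dihydropyridine-3,5-dicarboxylate (1.5 equiv), 4 Å MS, CH2Cl2, 0 °C → rt
Reagents that add atoms: none
Why: This is the same phosphoric-acid-catalysed quinone methide transfer hydrogenation as in step 3, run with the enantiomeric acid because C4' needs the opposite sense; C4 lies too far away across the linear alkyne to interfere, so the catalyst alone sets C4', and the bulky diarylmethyl group shields the alkyne terminus.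

**Step 10**
Reactants: 23 2-[(1S,4R)-4-{2-[(tert-butyldimethylsilyl)oxy]-4,6-dimethoxyphenyl}-1,4-bis(4-methoxyphenyl)but-2-yn-1-yl]-3,4,5,6-tetramethoxyphenol
Product: 24 2-[(1S,4R)-4-(2-hydroxy-4,6-dimethoxyphenyl)-1,4-bis(4-methoxyphenyl)but-2-yn-1-yl]-3,4,5,6-tetramethoxyphenol
Conditions: Bu4NF (1.2 equiv), AcOH (1.3 equiv), THF, 0 °C
Reagents that add atoms: none
Why: Buffered fluoride cleavage of an aryl silyl ether is mild enough to leave both base-sensitive propargylic stereocentres intact.

**Step 11**
Reactants: 24 2-[(1S,4R)-4-(2-hydroxy-4,6-dimethoxyphenyl)-1,4-bis(4-methoxyphenyl)but-2-yn-1-yl]-3,4,5,6-tetramethoxyphenol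
Product: 25 (3Z,4S,4'R)-5,5',6',7,7',8'-hexamethoxy-4,4'-bis(4-methoxyphenyl)-3,3'-bichromanylidene-2,2'-dione (octamethyl ether of the dehydro target)
Conditions: PdI2 (5 mol %), KI (50 mol %), CO/air 4:1 (40 atm), 3 Å MS, MeCN, 60 °C
Reagents that add atoms: carbon monoxide, [C-]#[O+]
Why: Proposed new method: either free phenol attacks CO bound to divalent palladium to give an aryloxycarbonylpalladium iodide (O1–C2), this adds syn across C3≡C3' (C2–C3), the alkenylpalladium so formed inserts a second CO (C3'–C2'), the remaining phenol captures the acylpalladium (C2'–O1'), and the zerovalent palladium released is reoxidised by O2 and HI by way of I2. The closest known reaction types are the PdI2/KI oxidative dialkoxycarbonylation of alkynes to maleic diesters and the PdI2/KI carbonylative double cyclisation of alkynes that carry two tethered heteronucleophiles; two phenols closing two lactones around an internal, doubly branched alkyne have not been shown. The first lactone ring closes in the 6-exo-dig mode during the acylpalladation and the second by attack of the phenol on the exocyclic acyl carbon (six-membered, exo-trig, or C–O reductive elimination from the seven-membered palladacycle), and both possible starting points of the cascade converge on 25. No stereocentre is created: C4 and C4' are carried through untouched, and the Z geometry (C2 cis to C2') follows directly from the suprafacial insertion. The selectivity needed is carbonylation ahead of 5-exo-dig or 6-endo-dig oxypalladation of the alkyne by a phenol, which is favoured by the high CO pressure and the tenfold excess of iodide (palladium is held as a weakly π-acidic iodocarbonyl complex) and by the two diarylmethyl groups that shield the alkyne from palladium not delivered through the tether. The neutral, base-free medium and moderate temperature are chosen so that the doubly benzylic, vinylogously acidic C4–H and C4'–H bonds of 25 are not ionised and the double bond does not slip into a ring to give a 4-arylcoumarin.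

**Step 12**
Reactants: 25 (3Z,4S,4'R)-5,5',6',7,7',8'-hexamethoxy-4,4'-bis(4-methoxyphenyl)-3,3'-bichromanylidene-2,2'-dione
Product: 26 (3R,4S,3'S,4'R)-5,5',6',7,7',8'-hexamethoxy-4,4'-bis(4-methoxyphenyl)-3,3'-bichromane-2,2'-dione
Conditions: H2 (5 atm), PtO2 (10 mol %), EtOAc, rt
Reagents that add atoms: none
Why: Heterogeneous catalytic hydrogenation adds both hydrogens suprafacially, and allylic strain across the Z alkene holds the two mirror-related C4 aryl groups pseudo-axial on one face, so the metal should bind the open face and set C3 as R and C3' as S, each cis to its neighbouring aryl group, while platinum in place of palladium keeps double-bond migration low.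

**Step 13**
Reactants: 26 (3R,4S,3'S,4'R)-5,5',6',7,7',8'-hexamethoxy-4,4'-bis(4-methoxyphenyl)-3,3'-bichromane-2,2'-dione
Product: 27 (3R,4S)-5,7-dihydroxy-4-(4-hydroxyphenyl)-3-[(3S,4R)-5,6,7,8-tetrahydroxy-4-(4-hydroxyphenyl)-2-oxochroman-3-yl]chroman-2-one (CNP0064734.3)
Conditions: BBr3 (16 equiv), CH2Cl2, −78 °C → rt, argon; then degassed H2O, 0 °C
Reagents that add atoms: none
Why: Boron tribromide cleavage of aryl methyl ethers spares aryl lactones and involves no base, so the epimerisable cis centres C3 and C3' should hold, and any acyl shift between the two oxygens ortho to C4a or C4a' is degenerate once all methyl groups are gone.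

**Compound list**

1 | 1,3,5-trimethoxybenzene | COc1cc(OC)cc(OC)c1 | starting material
2 | 4-methoxybenzoyl chloride | COc1ccc(cc1)C(=O)Cl | starting material
3 | (4-methoxyphenyl)(2,4,6-trimethoxyphenyl)methanone | COc1ccc(cc1)C(=O)c1c(OC)cc(OC)cc1OC | intermediate
4 | (2-hydroxy-4,6-dimethoxyphenyl)(4-methoxyphenyl)methanone | COc1ccc(cc1)C(=O)c1c(O)cc(OC)cc1OC | intermediate
5 | trimethylsilylacetylene | C[Si](C)(C)C#C | starting material
6 | lithium trimethylsilylacetylide | C[Si](C)(C)C#[C-].[Li+] | intermediate
7 | lithium 2-(4-methoxybenzoyl)-3,5-dimethoxyphenolate | [Li+].COc1ccc(cc1)C(=O)c1c([O-])cc(OC)cc1OC | intermediate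
8 | racemic 2-[1-hydroxy-1-(4-methoxyphenyl)-3-(trimethylsilyl)prop-2-yn-1-yl]-3,5-dimethoxyphenol | COc1ccc(cc1)C(O)(C#C[Si](C)(C)C)c1c(O)cc(OC)cc1OC | intermediate
9 | 3,5-dimethoxy-6-[1-(4-methoxyphenyl)-3-(trimethylsilyl)prop-2-yn-1-ylidene]cyclohexa-2,4-dien-1-one (ring A ortho-quinone methide) | O=C1C=C(OC)C=C(OC)C1=C(C#C[Si](C)(C)C)c1ccc(OC)cc1 | intermediate
10 | 2-[(1S)-1-(4-methoxyphenyl)-3-(trimethylsilyl)prop-2-yn-1-yl]-3,5-dimethoxyphenol | COc1cc(O)c(c(OC)c1)[C@H](c1ccc(OC)cc1)C#C[Si](C)(C)C | intermediate
11 | 2-[(1S)-1-(4-methoxyphenyl)prop-2-yn-1-yl]-3,5-dimethoxyphenol | COc1cc(O)c(c(OC)c1)[C@H](c1ccc(OC)cc1)C#C | intermediate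
12 | tert-butyl{2-[(1S)-1-(4-methoxyphenyl)prop-2-yn-1-yl]-3,5-dimethoxyphenoxy}dimethylsilane | COc1cc(O[Si](C)(C)C(C)(C)C)c(c(OC)c1)[C@H](c1ccc(OC)cc1)C#C | intermediate
13 | 1,2,3,4-tetramethoxybenzene | COc1ccc(OC)c(OC)c1OC | starting material
14 | (2,3,4,5-tetramethoxyphenyl)lithium | COc1cc([Li])c(OC)c(OC)c1OC | intermediate
15 | dimethyl (2,3,4,5-tetramethoxyphenyl)boronate | COB(OC)c1cc(OC)c(OC)c(OC)c1OC | intermediate
16 | 2,3,4,5-tetramethoxyphenol | COc1cc(O)c(OC)c(OC)c1OC | intermediate
17 | 2,3,4,5-tetramethoxyphenyl 4-methoxybenzoate | COc1ccc(cc1)C(=O)Oc1cc(OC)c(OC)c(OC)c1OC | intermediate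
18 | (2-hydroxy-3,4,5,6-tetramethoxyphenyl)(4-methoxyphenyl)methanone | COc1ccc(cc1)C(=O)c1c(O)c(OC)c(OC)c(OC)c1OC | intermediate
19 | lithium acetylide of 12 | COc1cc(O[Si](C)(C)C(C)(C)C)c(c(OC)c1)[C@H](c1ccc(OC)cc1)C#[C-].[Li+] | intermediate
20 | lithium 2-(4-methoxybenzoyl)-3,4,5,6-tetramethoxyphenolate | [Li+].COc1ccc(cc1)C(=O)c1c([O-])c(OC)c(OC)c(OC)c1OC | intermediate
21 | 2-[(4R)-4-{2-[(tert-butyldimethylsilyl)oxy]-4,6-dimethoxyphenyl}-1-hydroxy-1,4-bis(4-methoxyphenyl)but-2-yn-1-yl]-3,4,5,6-tetramethoxyphenol, both C1 epimers | COc1cc(O[Si](C)(C)C(C)(C)C)c(c(OC)c1)[C@H](c1ccc(OC)cc1)C#CC(O)(c1ccc(OC)cc1)c1c(OC)c(OC)c(OC)c(OC)c1O | intermediate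
22 | ring B ortho-quinone methide: 6-ylidene-2,3,4,5-tetramethoxycyclohexa-2,4-dien-1-one derived from 21, C4 as in 21 | COc1cc(O[Si](C)(C)C(C)(C)C)c(c(OC)c1)[C@H](c1ccc(OC)cc1)C#CC(c1ccc(OC)cc1)=C1C(=O)C(OC)=C(OC)C(OC)=C1OC | intermediate
23 | 2-[(1S,4R)-4-{2-[(tert-butyldimethylsilyl)oxy]-4,6-dimethoxyphenyl}-1,4-bis(4-methoxyphenyl)but-2-yn-1-yl]-3,4,5,6-tetramethoxyphenol | COc1cc(O[Si](C)(C)C(C)(C)C)c(c(OC)c1)[C@H](c1ccc(OC)cc1)C#C[C@H](c1ccc(OC)cc1)c1c(OC)c(OC)c(OC)c(OC)c1O | intermediate
24 | 2-[(1S,4R)-4-(2-hydroxy-4,6-dimethoxyphenyl)-1,4-bis(4-methoxyphenyl)but-2-yn-1-yl]-3,4,5,6-tetramethoxyphenol | COc1cc(O)c(c(OC)c1)[C@H](c1ccc(OC)cc1)C#C[C@H](c1ccc(OC)cc1)c1c(OC)c(OC)c(OC)c(OC)c1O | intermediate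
25 | (3Z,4S,4'R)-5,5',6',7,7',8'-hexamethoxy-4,4'-bis(4-methoxyphenyl)-3,3'-bichromanylidene-2,2'-dione | O=C1Oc2cc(OC)cc(OC)c2[C@H](c2ccc(OC)cc2)/C1=C1/C(=O)Oc2c(OC)c(OC)c(OC)c(OC)c2[C@H]1c1ccc(OC)cc1 | intermediate
26 | (3R,4S,3'S,4'R)-5,5',6',7,7',8'-hexamethoxy-4,4'-bis(4-methoxyphenyl)-3,3'-bichromane-2,2'-dione | O=C1Oc2cc(OC)cc(OC)c2[C@H](c2ccc(OC)cc2)[C@@H]1[C@H]1C(=O)Oc2c(OC)c(OC)c(OC)c(OC)c2[C@H]1c1ccc(OC)cc1 | intermediate
27 | (3R,4S)-5,7-dihydroxy-4-(4-hydroxyphenyl)-3-[(3S,4R)-5,6,7,8-tetrahydroxy-4-(4-hydroxyphenyl)-2-oxochroman-3-yl]chroman-2-one | O=C1Oc2cc(O)cc(O)c2[C@H](c2ccc(O)cc2)[C@@H]1[C@H]1C(=O)Oc2c(O)c(O)c(O)c(O)c2[C@H]1c1ccc(O)cc1 | target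

**Step count**

Total step count: 13.
Longest linear sequence: 11 (steps 1–5 and 8–13).

**Steps most likely to fail**

**Step 11.** Several processes could defeat the cascade:
- A phenol may add directly to the palladium-activated alkyne before CO is taken up.
- The hindered internal alkyne may fail to insert.
- The electron-rich rings may be iodinated or oxidised under the aerobic iodide conditions.
- The new double bond may drift into a ring.

The fallback uses known reactions only and sets out from 23. The ring B phenol is silylated as well (TBSCl, imidazole, DMF) to give the bis(tert-butyldimethylsilyl) ether F1. Nickel-catalysed reductive double carboxylation of the internal alkyne (Ni(acac)2, 2,2'-bipyridine, Zn, MgBr2, CO2 1 atm, DMF), a syn process, then gives after acidic work-up the 2,3-disubstituted maleic anhydride F2. HF·pyridine in THF removes both silyl groups, and a freed phenol opens the anhydride to the lactone acid F3. Carbodiimide dehydration (EDC·HCl, CH2Cl2, 0 °C) closes the second lactone, and the route is rejoined at 25.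

**Step 12.** Hydrogen uptake at the tetrasubstituted alkene may be slow. Metal-hydride-mediated migration of the double bond to C3=C4 may then erase C4, or the facial preference may be incomplete. The fallback sets out from 25 and replaces surface syn addition with stepwise electron transfer and protonation (SmI2, 2.5 equiv, THF–MeOH, −78 °C). Each samarium enolate should be protonated at C3 or C3' from the face opposite its own neighbouring aryl group, so the two cis relationships are set independently. The route is rejoined at 26, and no compound outside the list is made (F0).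

**Step 9.** Facial discrimination may be poor because the fully substituted ring B quinone methide can adopt both alkene geometries. Hydride transfer to this strongly stabilised acceptor may also be slow, or hydride may add at the alkyne terminus. The fallback sets out from 21 and gives up catalyst control. Ionic hydrogenation (Et3SiH, CF3CO2H, CH2Cl2, −78 °C) reduces the carbinol without bias. Because C4 is already homochiral, the two products are diastereomers: 23 and its C1 epimer F4. They are separated by chromatography, and the route is rejoined at 23.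

**Further compounds**

F1 | step 11 | bis(tert-butyldimethylsilyl) ether of 24 | COc1cc(O[Si](C)(C)C(C)(C)C)c(c(OC)c1)[C@H](c1ccc(OC)cc1)C#C[C@H](c1ccc(OC)cc1)c1c(OC)c(OC)c(OC)c(OC)c1O[Si](C)(C)C(C)(C)C
F2 | step 11 | 2,3-disubstituted maleic anhydride (furan-2,5-dione carrying the two silylated diarylmethyl groups at C3 and C4, configured as in 24) | COc1cc(O[Si](C)(C)C(C)(C)C)c(c(OC)c1)[C@H](c1ccc(OC)cc1)C1=C(C(=O)OC1=O)[C@H](c1ccc(OC)cc1)c1c(OC)c(OC)c(OC)c(OC)c1O[Si](C)(C)C(C)(C)C
F3 | step 11 | lactone acid: (Z)-2-[5,7-dimethoxy-4-(4-methoxyphenyl)-2-oxochroman-3-ylidene]-3-(2-hydroxy-3,4,5,6-tetramethoxyphenyl)-3-(4-methoxyphenyl)propanoic acid, configured as in 25 | O=C1Oc2cc(OC)cc(OC)c2[C@H](c2ccc(OC)cc2)/C1=C(/C(=O)O)[C@H](c1ccc(OC)cc1)c1c(OC)c(OC)c(OC)c(OC)c1O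
F0 | step 12 | none | none
F4 | step 9 | C1 epimer of 23, (1R,4R) | COc1cc(O[Si](C)(C)C(C)(C)C)c(c(OC)c1)[C@H](c1ccc(OC)cc1)C#C[C@@H](c1ccc(OC)cc1)c1c(OC)c(OC)c(OC)c(OC)c1O
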